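A leftover is easier to follow than a yield, so take the share of the substrate charged that is not yet target, and ask what fraction of it goes each second.

| setting | larch | alder | blue | green |
|---|---|---|---|---|
| substrate | 0.025 M | 0.038 M | 0.050 M | 0.050 M |
| partner | 0.060 M (fed, over 15 s) | 0.060 M (fed, over 15 s) | 0.0600 M (fed, over 15 s) | 0.0600 M (fed, over 15 s) |
| protic impurity | 2.5 mM | 2.5 mM | 2.50 mM | 2.50 mM |
| temperature | −45 °C | −25 °C |  |  |
| remark | run made earlier; the fed solution adds 0.20 times the starting volume | run made earlier; the fed solution adds 0.20 times the starting volume | at −40 °C throughout; the fed solution adds 0.20 times the starting volume | at −40 °C until 15 s, from then on at −10 °C; the fed solution adds 0.20 times the starting volume |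
| time |  |  | 3.0 min | 3.0 min |

| run | time / s | target / % |
|---|---|---|
| larch | 10.0 | 0 |
| larch | 15.0 | 0 |
| larch | 30.0 | 2.1 |
| larch | 60.0 | 4.5 |
| larch | 120 | 11.8 |
| alder | 10.0 | 2.9 |
| alder | 20.0 | 11.6 |
| alder | 30.0 | 18.2 |
| alder | 40.0 | 22.3 |
| alder | 60.0 | 29.1 |

(each reading ± 0.5 percentage points)

- charges are per starting volume, the dose included; the dosed solution carries all of it
- the earlier runs were read with a standard deviation of 0.5 percentage points

- which one finishes higher in amount of target, in percent of the substrate charged ("neither" within 2 percentage points) (blue / green / neither)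
- amount of target at the end, in percent of the substrate charged, blue
- amount of target at the end, in percent of the substrate charged, green

*What pace does larch show?* From 30.0 s to 120 s its leftover goes from 97.9 % to 88.2 %. The pace p, the natural log of that drop per second, is therefore 0.00116 s⁻¹.

*And alder?* From 20.0 s to 30.0 s, after its feed, alder gives 0.00776 s⁻¹, which is faster than larch, with the same partner charge.

*But does alder hold that pace?* No. From 40.0 s to 60.0 s it reads 0.00458 s⁻¹, so I can't assume that the whole leftover becomes target. I use the pace to say how far along a flask is, not how high it ends.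

*Then blue and green?* Spreading the log of the pace evenly over the degrees, blue at −40 °C has p = 0.00186 s⁻¹. Its half-time (half-life) h = ln(2)/p is 6.20 min. Green at −10 °C, reached beyond alder's temperature and so less firmly, has p = 0.0323 s⁻¹ and h = 0.358 min. After the change at 15 s, blue gets 0.444 half-times and green 7.69. My reckoning puts blue near 26.5 %.

*Finished needn't mean high. What of green?* I can't read its end. Still, alder already stood at 29.1 % at 60.0 s, above my figure for blue, so I put green ahead.

The forecast names blue, with 25 % (20 % to 30 %) for blue and 20 % (12 % to 30 %) for green: “Blue is probably slightly ahead, but this is uncertain.” My reckoning stands close to it on blue and differs on which flask ends higher.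

The flasks give 24.4 % for blue and 51.7 % for green, so green ends higher.

    substrate → intermediate (k = 0.0480 s⁻¹, Ea = 66.0 kJ mol⁻¹)
    partner + intermediate → target (k = 0.0610 L mol⁻¹ s⁻¹, Ea = 44.0 kJ mol⁻¹)
    2 intermediate → homo product (k = 0.0890 L mol⁻¹ s⁻¹, Ea = 39.0 kJ mol⁻¹)
    partner + protic impurity → quenched reagent (k = 5.60 L mol⁻¹ s⁻¹, Ea = 44.0 kJ mol⁻¹)
    (constants at −40 °C)

Green, with 7.69 half-times of 0.358 min, holds 0.542 % intermediate at 3.00 min, and its target still reads 52.3 % at 30.0 min. Blue, with 0.444 half-times, holds 35.8 % intermediate at 3.00 min, and its target reads 46.7 % at 30.0 min. Taking green's half-time over to the neighbour of green charged with 0.020 M of substrate, as a rough guess and nothing firmer, gives an unfinished share of 0.486 %. That neighbour holds 0.348 % intermediate at 3.00 min, with target at 72.7 %.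

(The numbers in the tables were generated by integration with made-up constants, noise included.)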